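**Retrosynthetic overview**
1. The target is a trans-fused eudesmane (ring A = C1–C5 and C10; ring B = C5–C10; 10β-CH3, 5α-H). The route rests on one feature: the cis-3α,4α-diol diester on C3/C4 of ring A is a masked C3=C4 alkene, and the ring bonds C4–C5 and C9–C10 sit at the two ends of one (E)-C5=C10 alkene of an open chain.
2. Late stage: C11 carbinol and C6=C7 ⇐ singlet-oxygen ene reaction of the 7(11)-en-8-one; angelate and acetate ⇐ 3α,4α-diol ⇐ OsO4 on C3=C4; C7=C11 ⇐ aldol of the C8 ketone with acetone.
3. Key disconnection: C4–C5 (ring A) and C9–C10 (ring B) together, by an enantioselective gold-catalysed cascade from acyclic 1,5-enyne silyl enol ether 13 to octalone 14.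
4. Chain: C8 enol ether ⇐ methyl ketone 11; C5–C6 ⇐ B-alkyl Suzuki coupling; C10 methyl and (E)-C5=C10 ⇐ carboalumination/iodination of hepta-1,5-diyne; C1–C2 ⇐ propargylic alkylation.
5. Ring order: no ring before step 7; ring A closes first and ring B second within that one step.

Key step: step 7

Numbering: eudesmane numbering is used for all bicyclic compounds (C14 = methyl on C10, C15 = methyl on C4; α = face of 5-H, β = face of the C10 methyl group).
Assumption: the target is taken as drawn, (3R,4S,5R,10R); the enantiomer of the digold catalyst is assumed to be the one that gives the (5R,10R) octalone, and the sense of induction is to be established in a test run.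

**Route**

Step 1
Reactants: 1 1-(trimethylsilyl)prop-1-yne; 2 1-bromobut-2-yne
Product: 4 hepta-1,5-diyn-1-yl(trimethyl)silane, via 3-lithio-1-(trimethylsilyl)prop-1-yne 3 (not isolated)
Conditions: n-BuLi, THF, −78 to −20 °C; then 2, −78 °C to rt
Reagents that add atoms: none
Why: Propargylic lithiation of the silylpropyne followed by SN2 alkylation of the primary propargylic bromide should join C1 to C2, because the silyl group keeps the ambident anion reacting at its CH2 end and a copper-free organolithium prefers direct over SN2′ displacement.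

Step 2
Reactants: 4 hepta-1,5-diyn-1-yl(trimethyl)silane
Product: 5 hepta-1,5-diyne
Conditions: K2CO3 (cat.), MeOH, rt; pentane extraction, careful distillation (volatile)
Reagents that add atoms: none
Why: Carbonate-catalysed methanolysis of the alkynyl C–Si bond (protodesilylation) should free the terminal alkyne and leave the methyl-capped alkyne untouched.

Step 3
Reactants: 5 hepta-1,5-diyne
Product: 7 (E)-1-iodo-2-methylhept-1-en-5-yne, via alkenyl(dimethyl)alane 6 (not isolated)
Conditions: Me3Al, Cp2ZrCl2 (cat.), H2O (1 equiv), CH2Cl2, −25 °C; then I2, THF, −25 to 0 °C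
Reagents that add atoms: trimethylaluminium, C[Al](C)C; iodine, II
Why: Zirconium-catalysed carboalumination of alkynes (water-accelerated variant) adds CH3 and Al syn across the terminal alkyne with CH3 on the inner carbon, the terminal alkyne reacting much faster than the internal one at low temperature, and iodinolysis of the C–Al bond with retention should give the (E)-iodide that carries the C10 methyl group and the alkene geometry.

Step 4
Reactants: 7 (E)-1-iodo-2-methylhept-1-en-5-yne; 8 2-methyl-2-vinyl-1,3-dioxolane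
Product: 10 2-methyl-2-[(E)-4-methylnon-3-en-7-yn-1-yl]-1,3-dioxolane, via B-alkyl-9-BBN 9 (not isolated)
Conditions: 8, 9-BBN, THF, 0 °C to rt; then 7, Pd(dppf)Cl2 (cat.), AsPh3, Cs2CO3, DMF/H2O, rt
Reagents that add atoms: none
Why: Anti-Markovnikov hydroboration of the vinyl ketal with 9-BBN and B-alkyl Suzuki–Miyaura coupling with the alkenyl iodide should form C5–C6 with retention of the (E)-geometry, the ketal serving as a ketone homoenolate equivalent that the borane and the base do not touch.

Step 5
Reactants: 10 2-methyl-2-[(E)-4-methylnon-3-en-7-yn-1-yl]-1,3-dioxolane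
Product: 11 (E)-6-methylundec-5-en-9-yn-2-one
Conditions: 1 M HCl, THF, rt
Reagents that add atoms: water, O
Why: Acid-catalysed ketal hydrolysis should release the methyl ketone under conditions too mild to hydrate the alkyne or move the trisubstituted alkene.

Step 6
Reactants: 11 (E)-6-methylundec-5-en-9-yn-2-one
Product: 13 (E)-6-methyl-2-(triisopropylsilyloxy)undeca-1,5-dien-9-yne, via lithium enolate 12 (not isolated)
Conditions: LiN(i-Pr)2, THF, −78 °C; then TIPSOTf, −78 to 0 °C
Reagents that add atoms: triisopropylsilyl trifluoromethanesulfonate, CC(C)[Si](OS(=O)(=O)C(F)(F)F)(C(C)C)C(C)C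
Why: Kinetic deprotonation with the hindered lithium amide at −78 °C takes a methyl proton, and O-silylation of the resulting enolate with the silyl triflate (kinetic silyl enol ether formation) should give the 2-silyloxy-1-alkene with C9 as the nucleophilic terminus.

Step 7
Reactants: 13 (E)-6-methyl-2-(triisopropylsilyloxy)undeca-1,5-dien-9-yne
Product: 14 (5R,10R)-11,12,13-trinoreudesm-3-en-8-one [(4aR,8aR)-5,8a-dimethyl-3,4,4a,7,8,8a-hexahydronaphthalen-2(1H)-one]
Conditions: (MeO-DTBM-BIPHEP)(AuCl)2 (5 mol %, antipode that gives the drawn configuration), AgSbF6 (5 mol %), MeOH (2 equiv), m-xylene, −20 °C to rt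
Reagents that add atoms: none
Why: Proposed new method: the cationic monovalent gold centre formed from the digold chloride and AgSbF6 binds the C3≡C4 alkyne, C5 of the (E)-alkene attacks C4 anti to gold, the tertiary C10 cation so formed is captured by C9 of the silyl enol ether, MeOH takes the silyl group from the silyloxycarbenium ion, and the proton set free cleaves the C3–Au bond to leave C3–H and the C3=C4 alkene. The closest known reaction type is the enantioselective 6-endo-dig polycyclisation of 1,5-enynes under chiral bisphosphine digold chloride/silver salt catalysis, established for terminal alkynes with oxygen, nitrogen and arene terminators, combined with the known gold-catalysed carbocyclisation of silyl enol ethers onto alkynes run with an alcohol as proton source; the internal alkyne and the silyl enol ether as cation terminator are the untested points. Ring A closes 6-endo-dig (both alkyne carbons end in the ring) and ring B closes by 6-endo-trig attack of the enol ether on the C10 cation (both enol carbons end in the ring). C5 and C10 are set together: anti addition of C4 and C9 to opposite faces of the (E)-C5=C10 alkene in a chair–chair fold fixes their relative configuration (trans fusion, 5-H anti to the C10 methyl), and the chiral bisphosphine on gold selects the alkene face that meets the alkyne and so the absolute configuration (5R,10R). The step needs the 6-endo-dig cation pathway over the cyclopropyl-carbene (bicyclo[3.1.0]hexene) pathway open to 1,5-enynes, which the methyl group on C10 secures by making C10 the cationic terminus, and it needs C–C capture of C10 ahead of proton loss or addition of MeOH, which the enol ether held in a chair six-ring array and the small amount of MeOH secure. The bulky triisopropylsilyl group is chosen so that the enol ether outlasts traces of acid until the cascade has run.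

Step 8
Reactants: 14 (5R,10R)-11,12,13-trinoreudesm-3-en-8-one
Product: 16 (5R,7R,10R)-11-hydroxyeudesm-3-en-8-one, via lithium C7 enolate 15 (not isolated)
Conditions: LiN(i-Pr)2, THF, −78 °C; then acetone, −78 °C; AcOH, −78 °C
Reagents that add atoms: acetone, CC(C)=O
Why: Kinetic enolisation should go toward C7, since C9 is flanked by the quaternary C10 with its axial methyl group, and the directed aldol addition of this lithium enolate to acetone, quenched cold to prevent retro-aldol cleavage, should give the C7 carbinol, whose C7 configuration (drawn equatorial; the epimer serves equally) is erased in step 9.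

Step 9
Reactants: 16 (5R,7R,10R)-11-hydroxyeudesm-3-en-8-one
Product: 18 (5R,10R)-eudesma-3,7(11)-dien-8-one, via tertiary mesylate 17 (not isolated)
Conditions: MsCl, Et3N, CH2Cl2, 0 °C; then DBU, rt
Reagents that add atoms: none
Why: Mesylation of the tertiary alcohol through sulfene and base-induced E1cB elimination via the C7 enolate (aldol dehydration) should give the conjugated tetrasubstituted C7=C11 enone, DBU also bringing any isopropenyl isomer into conjugation, without the acid that could move the C3=C4 alkene.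

Step 10
Reactants: 18 (5R,10R)-eudesma-3,7(11)-dien-8-one
Product: 19 (3R,4S,5R,10R)-3,4-dihydroxyeudesm-7(11)-en-8-one
Conditions: OsO4 (cat.), NMO, acetone/H2O, rt
Reagents that add atoms: osmium tetroxide, O=[Os](=O)(=O)=O; N-methylmorpholine N-oxide, C[N+]1([O-])CCOCC1; water, O
Why: Catalytic OsO4/NMO syn-dihydroxylation should take place at the electron-rich trisubstituted C3=C4 alkene and not at the electron-poor tetrasubstituted enone alkene, from the α face opposite to the axial C10 methyl group that overhangs C4, which sets C3 (R) and C4 (S) as the cis-3α,4α-diol.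

Step 11
Reactants: 19 (3R,4S,5R,10R)-3,4-dihydroxyeudesm-7(11)-en-8-one; 20 angelic acid
Product: 22 (3R,4S,5R,10R)-3-(angeloyloxy)-4-hydroxyeudesm-7(11)-en-8-one, via mixed anhydride 21 (not isolated)
Conditions: 20, 2,4,6-trichlorobenzoyl chloride, Et3N, toluene, rt; then 19, 75 °C
Reagents that add atoms: none
Why: Yamaguchi-type esterification through the mixed 2,4,6-trichlorobenzoic anhydride, run without a nucleophilic catalyst, should acylate the secondary C3 hydroxyl and not the tertiary C4 hydroxyl, and it is the mode of activation under which angelic acid is transferred without Z to E isomerisation to the tiglate.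

Step 12
Reactants: 22 (3R,4S,5R,10R)-3-(angeloyloxy)-4-hydroxyeudesm-7(11)-en-8-one
Product: 23 (3R,4S,5R,10R)-4-acetoxy-3-(angeloyloxy)eudesm-7(11)-en-8-one
Conditions: Ac2O, Sc(OTf)3 (cat.), MeCN, −20 °C
Reagents that add atoms: acetic anhydride, CC(=O)OC(C)=O
Why: Lewis acid-catalysed acylation (Sc(OTf)3 activation of the anhydride) acetylates hindered tertiary alcohols at low temperature, where elimination at C4 and isomerisation of the angelate are not expected.

Step 13
Reactants: 23 (3R,4S,5R,10R)-4-acetoxy-3-(angeloyloxy)eudesm-7(11)-en-8-one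
Product: 25 (3R,4S,5R,10R)-4-acetoxy-3-(angeloyloxy)-11-hydroxyeudesm-6-en-8-one, via C11 hydroperoxide 24 (not isolated)
Conditions: O2, tetraphenylporphyrin (cat.), hν (λ > 500 nm), CH2Cl2, −20 °C; then PPh3, −20 °C to rt
Reagents that add atoms: dioxygen, O=O
Why: Schenck ene reaction: singlet oxygen should add at C11 of the s-cis-locked isopropylidene enone and take the allylic hydrogen from C6, the ring CH2 geminal to the carbonyl group (the gem selectivity known for enones such as pulegone), so that the alkene moves to C6=C7, the tetrasubstituted alkene reacting ahead of the less electron-rich angelate, and PPh3 then reduces the tertiary hydroperoxide to the C11 alcohol.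

**Compound list**
1 | 1-(trimethylsilyl)prop-1-yne | CC#C[Si](C)(C)C | starting material
2 | 1-bromobut-2-yne | CC#CCBr | starting material
3 | 3-lithio-1-(trimethylsilyl)prop-1-yne | [Li]CC#C[Si](C)(C)C | intermediate
4 | hepta-1,5-diyn-1-yl(trimethyl)silane | CC#CCCC#C[Si](C)(C)C | intermediate
5 | hepta-1,5-diyne | CC#CCCC#C | intermediate
6 | dimethyl[(E)-2-methylhept-1-en-5-yn-1-yl]alane | CC#CCC/C(C)=C/[Al](C)C | intermediate
7 | (E)-1-iodo-2-methylhept-1-en-5-yne | CC#CCC/C(C)=C/I | intermediate
8 | 2-methyl-2-vinyl-1,3-dioxolane | C=CC1(C)OCCO1 | starting material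
9 | 9-[2-(2-methyl-1,3-dioxolan-2-yl)ethyl]-9-borabicyclo[3.3.1]nonane (B-alkyl-9-BBN) | CC1(CCB2C3CCCC2CCC3)OCCO1 | intermediate
10 | 2-methyl-2-[(E)-4-methylnon-3-en-7-yn-1-yl]-1,3-dioxolane | CC#CCC/C(C)=C/CCC1(C)OCCO1 | intermediate
11 | (E)-6-methylundec-5-en-9-yn-2-one | CC#CCC/C(C)=C/CCC(C)=O | intermediate
12 | lithium (E)-6-methylundeca-1,5-dien-9-yn-2-olate | CC#CCC/C(C)=C/CCC(=C)O[Li] | intermediate
13 | (E)-6-methyl-2-(triisopropylsilyloxy)undeca-1,5-dien-9-yne | CC#CCC/C(C)=C/CCC(=C)O[Si](C(C)C)(C(C)C)C(C)C | intermediate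
14 | (5R,10R)-11,12,13-trinoreudesm-3-en-8-one (trans-fused) | CC1=CCC[C@]2(C)CC(=O)CC[C@@H]12 | intermediate
15 | lithium (5R,10R)-11,12,13-trinoreudesma-3,7-dien-8-olate | CC1=CCC[C@]2(C)CC(O[Li])=CC[C@@H]12 | intermediate
16 | (5R,7R,10R)-11-hydroxyeudesm-3-en-8-one | CC1=CCC[C@]2(C)CC(=O)[C@@H](C(C)(C)O)C[C@@H]12 | intermediate
17 | (5R,7R,10R)-11-(methanesulfonyloxy)eudesm-3-en-8-one | CC1=CCC[C@]2(C)CC(=O)[C@@H](C(C)(C)OS(C)(=O)=O)C[C@@H]12 | intermediate
18 | (5R,10R)-eudesma-3,7(11)-dien-8-one | CC1=CCC[C@]2(C)CC(=O)C(=C(C)C)C[C@@H]12 | intermediate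
19 | (3R,4S,5R,10R)-3,4-dihydroxyeudesm-7(11)-en-8-one (3α,4α-diol) | O[C@@H]1CC[C@]2(C)CC(=O)C(=C(C)C)C[C@H]2[C@]1(C)O | intermediate
20 | angelic acid [(Z)-2-methylbut-2-enoic acid] | C/C=C(/C)C(=O)O | starting material
21 | (Z)-2-methylbut-2-enoic 2,4,6-trichlorobenzoic anhydride | C/C=C(/C)C(=O)OC(=O)c1c(Cl)cc(Cl)cc1Cl | intermediate
22 | (3R,4S,5R,10R)-3-(angeloyloxy)-4-hydroxyeudesm-7(11)-en-8-one | C/C=C(/C)C(=O)O[C@@H]1CC[C@]2(C)CC(=O)C(=C(C)C)C[C@H]2[C@]1(C)O | intermediate
23 | (3R,4S,5R,10R)-4-acetoxy-3-(angeloyloxy)eudesm-7(11)-en-8-one | C/C=C(/C)C(=O)O[C@@H]1CC[C@]2(C)CC(=O)C(=C(C)C)C[C@H]2[C@]1(C)OC(C)=O | intermediate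
24 | (3R,4S,5R,10R)-4-acetoxy-3-(angeloyloxy)-11-hydroperoxyeudesm-6-en-8-one | C/C=C(/C)C(=O)O[C@@H]1CC[C@]2(C)CC(=O)C(C(C)(C)OO)=C[C@H]2[C@]1(C)OC(C)=O | intermediate
25 | (3R,4S,5R,10R)-4-acetoxy-3-(angeloyloxy)-11-hydroxyeudesm-6-en-8-one (CNP0351454.1) | C/C=C(/C)C(=O)O[C@@H]1CC[C@]2(C)CC(=O)C(C(C)(C)O)=C[C@H]2[C@]1(C)OC(C)=O | target

**Step count**
Total: 13 steps. Longest linear sequence: 13 steps (1 and 2 to 25).

**Steps most likely to fail**

Step 7 (proposed new method). What may go wrong: loss of the silyl group from the enol ether before the cascade starts, arrest after ring A with proton loss from the C10 cation, poor enantiofacial selection, or sluggish activation of the internal alkyne.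
Fallback (known chemistry, ring A by annulation onto a preformed ring B). It sets out from none of the numbered compounds: it replaces steps 1 to 7 and compounds 1 to 13 as a whole, and it comes back to the route at 14.
- Commercial racemic 7-methyl-1,4-dioxaspiro[4.5]decan-8-one F1 is condensed with (R)-1-phenylethylamine (toluene, reflux, water removal) to the imine F2.
- The secondary enamine tautomer of F2 adds to pent-1-en-3-one (THF, rt) on the face set by the auxiliary, giving the Michael adduct imine F3; this is the asymmetric Michael addition of a chiral imine, and the (R)-amine is the one expected to give the 10R centre by analogy with 2-methylcyclohexanone.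
- Aqueous AcOH hydrolyses F3 to (7R)-7-methyl-7-(3-oxopentyl)-1,4-dioxaspiro[4.5]decan-8-one F4.
- NaOMe in MeOH closes ring A (Robinson annulation) to (10R)-8,8-(ethylenedioxy)-11,12,13-trinoreudesm-4-en-3-one F5.
- Li/NH3 with t-BuOH (1 equiv) gives the trans-fused lithium C3 enolate F6, which PhNTf2 traps as the enol triflate F7 with C3=C4 in place.
- Pd(OAc)2/PPh3, Bu3N and HCO2H in DMF remove the triflate to give (5R,10R)-8,8-(ethylenedioxy)-11,12,13-trinoreudesm-3-ene F8.
- PPTS in wet acetone hydrolyses the ketal to 14.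

Step 13. What may go wrong: hydrogen abstraction from the C12/C13 methyl groups instead of C6 (giving the deconjugated C7 hydroperoxide), or competing oxygenation of the angelate.
Fallback (the C11 hydroxyl is kept from the aldol and the C6=C7 alkene is made by dehydrogenation). It sets out from 16 and comes back to the route at 25.
- The tertiary hydroxyl of 16 is silylated (TESOTf, 2,6-lutidine, CH2Cl2, −78 °C) to (5R,7R,10R)-11-(triethylsilyloxy)eudesm-3-en-8-one F9.
- IBX (DMSO/fluorobenzene, 70 °C) dehydrogenates the ketone, which can only go toward C6 because C10 is quaternary, to (5R,10R)-11-(triethylsilyloxy)eudesma-3,6-dien-8-one F10.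
- OsO4/NMO as in step 10 gives (3R,4S,5R,10R)-3,4-dihydroxy-11-(triethylsilyloxy)eudesm-6-en-8-one F11.
- Mixed anhydride 21 as in step 11 gives the 3-angelate F12.
- Ac2O, 4-pyrrolidinopyridine and Et3N (40 °C) give the 3-angelate 4-acetate F13; the Lewis acid of step 12 is avoided because it would cleave the silyl ether.
- HF·pyridine in THF removes the silyl group to give 25.

Step 12. What may go wrong: slow acylation of the hindered tertiary hydroxyl, migration of the angeloyl group from O3 to O4 under the Lewis acid, or Z to E isomerisation of the angelate.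
Fallback (the acetate is installed before the angelate, under forcing conditions, with O3 protected). It sets out from 19 and comes back to the route at 23.
- TESCl and imidazole in DMF silylate the secondary hydroxyl of 19 to (3R,4S,5R,10R)-4-hydroxy-3-(triethylsilyloxy)eudesm-7(11)-en-8-one F14.
- Ac2O, DMAP and Et3N (50 °C) give (3R,4S,5R,10R)-4-acetoxy-3-(triethylsilyloxy)eudesm-7(11)-en-8-one F15.
- HF·pyridine (THF, 0 °C; acidic, to suppress acetyl migration) gives (3R,4S,5R,10R)-4-acetoxy-3-hydroxyeudesm-7(11)-en-8-one F16.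
- Esterification with mixed anhydride 21 as in step 11 gives 23.

**Further compounds**
F1 | step 7 | 7-methyl-1,4-dioxaspiro[4.5]decan-8-one (racemic) | CC1CC2(CCC1=O)OCCO2
F2 | step 7 | 7-methyl-N-[(1R)-1-phenylethyl]-1,4-dioxaspiro[4.5]decan-8-imine | C[C@@H](N=C1CCC2(CC1C)OCCO2)c1ccccc1
F3 | step 7 | 1-[(7R)-7-methyl-8-{[(1R)-1-phenylethyl]imino}-1,4-dioxaspiro[4.5]decan-7-yl]pentan-3-one | CCC(=O)CC[C@]1(C)CC2(CCC1=N[C@H](C)c1ccccc1)OCCO2
F4 | step 7 | (7R)-7-methyl-7-(3-oxopentyl)-1,4-dioxaspiro[4.5]decan-8-one | CCC(=O)CC[C@]1(C)CC2(CCC1=O)OCCO2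
F5 | step 7 | (10R)-8,8-(ethylenedioxy)-11,12,13-trinoreudesm-4-en-3-one | CC1=C2CCC3(OCCO3)C[C@@]2(C)CCC1=O
F6 | step 7 | lithium (5R,10R)-8,8-(ethylenedioxy)-11,12,13-trinoreudesm-3-en-3-olate | CC1=C(O[Li])CC[C@]2(C)CC3(OCCO3)CC[C@@H]12
F7 | step 7 | (5R,10R)-8,8-(ethylenedioxy)-11,12,13-trinoreudesm-3-en-3-yl trifluoromethanesulfonate | CC1=C(OS(=O)(=O)C(F)(F)F)CC[C@]2(C)CC3(OCCO3)CC[C@@H]12
F8 | step 7 | (5R,10R)-8,8-(ethylenedioxy)-11,12,13-trinoreudesm-3-ene | CC1=CCC[C@]2(C)CC3(OCCO3)CC[C@@H]12
F9 | step 13 | (5R,7R,10R)-11-(triethylsilyloxy)eudesm-3-en-8-one | CC1=CCC[C@]2(C)CC(=O)[C@@H](C(C)(C)O[Si](CC)(CC)CC)C[C@@H]12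
F10 | step 13 | (5R,10R)-11-(triethylsilyloxy)eudesma-3,6-dien-8-one | CC1=CCC[C@]2(C)CC(=O)C(C(C)(C)O[Si](CC)(CC)CC)=C[C@@H]12
F11 | step 13 | (3R,4S,5R,10R)-3,4-dihydroxy-11-(triethylsilyloxy)eudesm-6-en-8-one | O[C@@H]1CC[C@]2(C)CC(=O)C(C(C)(C)O[Si](CC)(CC)CC)=C[C@H]2[C@]1(C)O
F12 | step 13 | (3R,4S,5R,10R)-3-(angeloyloxy)-4-hydroxy-11-(triethylsilyloxy)eudesm-6-en-8-one | C/C=C(/C)C(=O)O[C@@H]1CC[C@]2(C)CC(=O)C(C(C)(C)O[Si](CC)(CC)CC)=C[C@H]2[C@]1(C)O
F13 | step 13 | (3R,4S,5R,10R)-4-acetoxy-3-(angeloyloxy)-11-(triethylsilyloxy)eudesm-6-en-8-one | C/C=C(/C)C(=O)O[C@@H]1CC[C@]2(C)CC(=O)C(C(C)(C)O[Si](CC)(CC)CC)=C[C@H]2[C@]1(C)OC(C)=O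
F14 | step 12 | (3R,4S,5R,10R)-4-hydroxy-3-(triethylsilyloxy)eudesm-7(11)-en-8-one | CC[Si](CC)(CC)O[C@@H]1CC[C@]2(C)CC(=O)C(=C(C)C)C[C@H]2[C@]1(C)O
F15 | step 12 | (3R,4S,5R,10R)-4-acetoxy-3-(triethylsilyloxy)eudesm-7(11)-en-8-one | CC[Si](CC)(CC)O[C@@H]1CC[C@]2(C)CC(=O)C(=C(C)C)C[C@H]2[C@]1(C)OC(C)=O
F16 | step 12 | (3R,4S,5R,10R)-4-acetoxy-3-hydroxyeudesm-7(11)-en-8-one | O[C@@H]1CC[C@]2(C)CC(=O)C(=C(C)C)C[C@H]2[C@]1(C)OC(C)=O
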